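## Retrosynthetic overview

1. The target (8) is a 3-bromo-oxane joined to a 4-bromo-3-chloro-4-methylcyclohexane. Oxane C-6 (S) and cyclohexane C-1 (S) are the two stereocentres of commercial (−)-α-bisabolol (1), used as chiral pool; the oxane comes from bromoetherification of 1.
2. Enabling feature: in the carbocycle, C-4 carries CH3 and Br, the neighbouring C-3 carries Cl trans to Br, and C-2 is CH2. H and Br thus sit 1,3 across the CHCl carbon with Br on the more substituted end, which is the pattern of Markovnikov HBr addition across the C-1–C-5 fusion bond of a 6-chloro-5-methylbicyclo[3.1.0]hexane (7). Direct BrCl addition to the parent methylcyclohexene should put Cl, not Br, on the tertiary carbon.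
3. Disconnections: 8 ⇒ 7 (ring-enlarging hydrobromination, cyclopentane → cyclohexane) ⇒ cyclopentene 6 (chlorocarbene [2+1]) ⇒ enal 5 (decarbonylation) ⇒ keto aldehyde 4 (aldol condensation) ⇒ cyclohexene 2 (C=C cleavage) ⇒ 1.
4. Ring order: oxane (step 1); the bisabolol cyclohexene is cut open (step 2) and reclosed one carbon smaller as a cyclopentene (step 3); cyclopropane (step 5); cyclohexane by one-carbon enlargement of the cyclopentane (step 6).

Key step: step 6

Remark: natural (−)-α-bisabolol is taken as the (S,S) isomer, (2S)-6-methyl-2-[(1S)-4-methylcyclohex-3-en-1-yl]hept-5-en-2-ol; both centres are carried unchanged to the target.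

## Route

Step 1
Reactants: 1 (−)-α-bisabolol
Product: 2 (3R,6S)-3-bromo-2,2,6-trimethyl-6-[(1S)-4-methylcyclohex-3-en-1-yl]oxane
Conditions: 2,4,4,6-tetrabromocyclohexa-2,5-dien-1-one (1.05 equiv), MeNO2, 0 °C to rt, dark
Reagents that add atoms: 2,4,4,6-tetrabromocyclohexa-2,5-dien-1-one, O=C1C(Br)=CC(Br)(Br)C=C1Br
Why: Bromoetherification (6-endo, Markovnikov): the side-chain bromonium ion is opened by the tertiary hydroxyl at the dimethyl-substituted carbon through a chair with Br and the cyclohexenyl group equatorial and the C-6 methyl axial, which should set C-3 (R) relative to the fixed C-6; the ring alkene can only be trapped through a boat and should revert.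

Step 2
Reactants: 2 (3R,6S)-3-bromo-2,2,6-trimethyl-6-[(1S)-4-methylcyclohex-3-en-1-yl]oxane
Product: 4 (3S)-3-[(2S,5R)-5-bromo-2,6,6-trimethyloxan-2-yl]-6-oxoheptanal, via secondary ozonide 3 (not isolated)
Conditions: O3, CH2Cl2, −78 °C; then Me2S, −78 °C to rt
Reagents that add atoms: ozone, [O-][O+]=O
Why: Ozonolysis (Criegee mechanism) of the only remaining alkene with reductive work-up; no stereocentre is touched, and the old ring CH becomes C-3 of the chain, which is not enolisable.

Step 3
Reactants: 4 (3S)-3-[(2S,5R)-5-bromo-2,6,6-trimethyloxan-2-yl]-6-oxoheptanal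
Product: 5 (5S)-5-[(2S,5R)-5-bromo-2,6,6-trimethyloxan-2-yl]-2-methylcyclopent-1-ene-1-carbaldehyde
Conditions: piperidine (0.2 equiv), AcOH (0.2 equiv), toluene, 80 °C
Reagents that add atoms: none
Why: Intramolecular aldol condensation in which the aldehyde-derived enamine attacks the methyl ketone and water is lost, the known regiochemistry for 6-oxoheptanals from 1-methylcyclohexenes; the stereocentre next to the new alkene has no acidifying carbonyl in conjugation and should be retained.

Step 4
Reactants: 5 (5S)-5-[(2S,5R)-5-bromo-2,6,6-trimethyloxan-2-yl]-2-methylcyclopent-1-ene-1-carbaldehyde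
Product: 6 (3R,6S)-3-bromo-2,2,6-trimethyl-6-[(1S)-3-methylcyclopent-2-en-1-yl]oxane
Conditions: RhCl3·3H2O (5 mol %), 1,3-bis(diphenylphosphino)propane (10 mol %), diglyme, 160 °C, N2 stream
Reagents that add atoms: none
Why: Tsuji–Wilkinson decarbonylation (formyl C–H oxidative addition, CO de-insertion, C–H reductive elimination) should replace CHO by H at the same vinylic carbon, excising the old ring CH carbon and leaving the trisubstituted cyclopentene in place.

Step 5
Reactants: 6 (3R,6S)-3-bromo-2,2,6-trimethyl-6-[(1S)-3-methylcyclopent-2-en-1-yl]oxane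
Product: 7 (3R,6S)-3-bromo-6-[(1R,2S,5S,6R)-6-chloro-5-methylbicyclo[3.1.0]hexan-2-yl]-2,2,6-trimethyloxane (cyclopropane anti to the oxanyl group, chlorine endo)
Conditions: CH2Cl2 (excess), NaN(SiMe3)2 (3 equiv, slow addition), pentane, −30 °C to rt
Reagents that add atoms: dichloromethane, ClCCl
Why: α-Elimination gives a chlorocarbenoid that adds stereospecifically ([2+1] cycloaddition) to the electron-rich trisubstituted alkene; attack should come anti to the fully substituted oxanyl carbon on the allylic centre (sets C-1 and C-5), and chlorine should end endo, following the syn preference of chlorocarbenoids for the more alkylated side (sets C-6); the equatorial secondary bromide has no anti-periplanar hydrogen for E2.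

Step 6
Reactants: 7 (3R,6S)-3-bromo-6-[(1R,2S,5S,6R)-6-chloro-5-methylbicyclo[3.1.0]hexan-2-yl]-2,2,6-trimethyloxane
Product: 8 (3R,6S)-3-bromo-6-[(1S,3R,4R)-4-bromo-3-chloro-4-methylcyclohexyl]-2,2,6-trimethyloxane
Conditions: HBr (33% in AcOH, 3 equiv), CH2Cl2, −20 °C to 10 °C
Reagents that add atoms: hydrogen bromide, Br
Why: Proposed new method: the proton should attack the most electron-rich cyclopropane bond of 7, the C-1–C-5 fusion bond, in the Markovnikov sense (H to the bridgehead CH, charge to the methyl-bearing C-5), so that fission of this bond turns the cyclopentane into a 1-methylcyclohexyl cation with an axial β-chlorine, a chloronium-type ion that no electrophilic chlorine reagent could form next to bromide, and bromide captures it at the tertiary carbon. The closest known reaction types are the protolytic Markovnikov hydrohalogenation of alkylcyclopropanes, the acid-induced ring enlargement of bicyclo[n.1.0]alkanes by fusion-bond cleavage and the anti hydrobromination of allylic chlorides; new is the use of a monochlorocyclopropane so that C–C protonation delivers a vicinal bromochloride. No ring is closed by cyclisation: the six-membered ring arises by one-carbon enlargement of the five-membered ring when the zero-atom bridge breaks, the former CHCl bridge becoming cyclohexane C-3 and the protonated bridgehead becoming the C-2 methylene. The only new stereocentre, cyclohexane C-4, is controlled by the chlorine-bearing centre: bromide should add axially and anti-periplanar to the axial C–Cl bond (chlorine bridging, chair-like transition state with the oxanyl group equatorial), giving the trans-diaxial bromochloride with equatorial methyl, while C-1 and C-3 are carried over from 7. The step needs fusion-bond cleavage (secured by the methyl group, which makes the cation tertiary, and by chlorine, which deactivates its own two bonds and disfavours protonation at its carbon), anti capture (secured by the endo chlorine) and survival of the di-tertiary ether (cold anhydrous acid, short contact).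

## Compound list

1 | (−)-α-bisabolol, (2S)-6-methyl-2-[(1S)-4-methylcyclohex-3-en-1-yl]hept-5-en-2-ol | O[C@](C)([C@H]1CCC(C)=CC1)CCC=C(C)C | starting material
2 | (3R,6S)-3-bromo-2,2,6-trimethyl-6-[(1S)-4-methylcyclohex-3-en-1-yl]oxane | CC1(C)O[C@](C)([C@H]2CCC(C)=CC2)CC[C@H]1Br | intermediate
3 | secondary ozonide of 2: 1-methyl-7,8,9-trioxabicyclo[4.2.1]nonane carrying the (2S,5R)-5-bromo-2,6,6-trimethyloxan-2-yl group at C-4 (S), both bridgehead configurations | CC1(C)O[C@](C)([C@H]2CCC3(C)OOC(C2)O3)CC[C@H]1Br | intermediate (not isolated)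
4 | (3S)-3-[(2S,5R)-5-bromo-2,6,6-trimethyloxan-2-yl]-6-oxoheptanal | CC1(C)O[C@](C)([C@H](CC=O)CCC(C)=O)CC[C@H]1Br | intermediate
5 | (5S)-5-[(2S,5R)-5-bromo-2,6,6-trimethyloxan-2-yl]-2-methylcyclopent-1-ene-1-carbaldehyde | CC1(C)O[C@](C)([C@H]2CCC(C)=C2C=O)CC[C@H]1Br | intermediate
6 | (3R,6S)-3-bromo-2,2,6-trimethyl-6-[(1S)-3-methylcyclopent-2-en-1-yl]oxane | CC1(C)O[C@](C)([C@H]2CCC(C)=C2)CC[C@H]1Br | intermediate
7 | (3R,6S)-3-bromo-6-[(1R,2S,5S,6R)-6-chloro-5-methylbicyclo[3.1.0]hexan-2-yl]-2,2,6-trimethyloxane | CC1(C)O[C@](C)([C@H]2CC[C@]3(C)[C@H](Cl)[C@H]23)CC[C@H]1Br | intermediate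
8 | (3R,6S)-3-bromo-6-[(1S,3R,4R)-4-bromo-3-chloro-4-methylcyclohexyl]-2,2,6-trimethyloxane | CC1(C)O[C@](C)([C@H]2CC[C@@](C)(Br)[C@H](Cl)C2)CC[C@H]1Br | target

## Step count and risks

Total steps: 6. Longest linear sequence: 6 (from 1).

Steps most likely to fail:

**Step 6 (Proposed new method).** The deactivated chlorocyclopropane may not be protonated at all, or protonation may cleave an exocyclic cyclopropane bond so that no ring enlargement occurs. The acid may also cleave the di-tertiary ether, or bromide may be captured syn to chlorine. The fallback sets out from 2 and returns to the route at 8, forgoing the ring enlargement. Ene-type allylic chlorination of the ring alkene of 2 (NaOCl, CeCl3·7H2O, CH2Cl2/H2O, 0 °C) is known to turn 1-methylcyclohexenes into 2-methylidenecyclohexyl chlorides. Axial delivery of chlorine to the less substituted alkene carbon should give (3R,6S)-3-bromo-6-[(1S,3R)-3-chloro-4-methylidenecyclohexyl]-2,2,6-trimethyloxane F1; the endocyclic alkene isomer would converge in the next operation. Ionic Markovnikov addition of HBr (CH2Cl2, −78 °C) to the 1,1-disubstituted alkene, anti to the allylic chlorine, should then give 8. The weak point of this alternative is the face selectivity of the chlorination.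

**Step 5.** The endo/exo selectivity at the carbene carbon may be poor, the strong amide base may dehydrobrominate the secondary bromide, and the hindered alkene may convert incompletely. The fallback sets out from 6 and returns at 7. Phase-transfer addition of bromochlorocarbene (CHBr2Cl, 50% aqueous NaOH, BnEt3NCl, CH2Cl2, rt; no soluble strong base) should give (3R,6S)-3-bromo-6-[(1R,2S,5S,6S)-6-bromo-6-chloro-5-methylbicyclo[3.1.0]hexan-2-yl]-2,2,6-trimethyloxane F2 (bromine exo, chlorine endo), separated from its epimer at the dihalogenated carbon. Selective bromine–lithium exchange at the cyclopropane (n-BuLi, THF, −100 °C) should give the 6-endo-chloro-6-exo-lithio carbenoid (3R,6S)-3-bromo-6-[(1R,2S,5S)-6-chloro-6-lithio-5-methylbicyclo[3.1.0]hexan-2-yl]-2,2,6-trimethyloxane F3. Protonation in place with MeOH, with retention, then gives 7.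

**Step 1.** Bromonium formation may compete at the ring alkene, 5-exo closure to the oxolane may compete with 6-endo closure, and diastereocontrol at the bromine-bearing carbon may be weak. The fallback sets out from 1 and returns at 2. Reversible mercuricyclisation (Hg(OCOCF3)2, MeNO2, 0 °C) should give the equatorial organomercurial [(3R,6S)-2,2,6-trimethyl-6-[(1S)-4-methylcyclohex-3-en-1-yl]oxan-3-yl]mercury trifluoroacetate F4. Anion exchange (aqueous KBr) gives bromo[(3R,6S)-2,2,6-trimethyl-6-[(1S)-4-methylcyclohex-3-en-1-yl]oxan-3-yl]mercury F5. Brominative demercuration (Br2, LiBr, pyridine, 0 °C) then gives 2, with the epimeric bromide to be separated.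

## Further compounds

F1 | step 6 | (3R,6S)-3-bromo-6-[(1S,3R)-3-chloro-4-methylidenecyclohexyl]-2,2,6-trimethyloxane | CC1(C)O[C@](C)([C@H]2CCC(=C)[C@H](Cl)C2)CC[C@H]1Br
F2 | step 5 | (3R,6S)-3-bromo-6-[(1R,2S,5S,6S)-6-bromo-6-chloro-5-methylbicyclo[3.1.0]hexan-2-yl]-2,2,6-trimethyloxane | CC1(C)O[C@](C)([C@H]2CC[C@]3(C)[C@](Br)(Cl)[C@H]23)CC[C@H]1Br
F3 | step 5 | (3R,6S)-3-bromo-6-[(1R,2S,5S)-6-chloro-6-lithio-5-methylbicyclo[3.1.0]hexan-2-yl]-2,2,6-trimethyloxane (chlorine endo, lithium exo) | CC1(C)O[C@](C)([C@H]2CC[C@]3(C)[C@]([Li])(Cl)[C@H]23)CC[C@H]1Br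
F4 | step 1 | [(3R,6S)-2,2,6-trimethyl-6-[(1S)-4-methylcyclohex-3-en-1-yl]oxan-3-yl]mercury trifluoroacetate | CC1(C)O[C@](C)([C@H]2CCC(C)=CC2)CC[C@H]1[Hg]OC(=O)C(F)(F)F
F5 | step 1 | bromo[(3R,6S)-2,2,6-trimethyl-6-[(1S)-4-methylcyclohex-3-en-1-yl]oxan-3-yl]mercury | CC1(C)O[C@](C)([C@H]2CCC(C)=CC2)CC[C@H]1[Hg]Br
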